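**Strategy.** The cyclohexene is numbered C1 (CHOBz next to the quaternary carbon), C2=C3, C4 (CHOBz), C5 (CHOH) and C6 (quaternary), with C7 the hydroxymethyl carbon. The chain C7–C6–C1–C2=C3 is a masked pent-4-enoic acid, the retron of a Claisen rearrangement. Everything therefore rests on an Ireland–Claisen rearrangement of a δ-lactone silyl ketene acetal: one operation forms the C1–C6 bond, closes the carbocycle, sets the quaternary C6 and the C1 stereocentres and creates the cis C2=C3 alkene. The precursor is a sugar-like L-gulo lactone whose ring oxygen sits on C3 and which carries a (Z)-2-benzoyloxyvinyl arm (C2=C1); its one catalytically set stereocentre relays all others.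

Key step: step 9

Remark on numbering: the carbon numbers of the target (C1–C7) are used for every intermediate; in the lactones the ring is O–C7(=O)–C6–C5–C4–C3 and the side chain is C2–C1.

Assumption: (S,S)-ProPhenol is taken as the ligand enantiomer that sends the alkynylzinc to the Si face of furfural; if the sense is the opposite, (R,R)-ProPhenol is used.

**Step 1**
Reactants: 1 furfural; 2 trimethylsilylacetylene
Product: 4 (S)-1-(furan-2-yl)prop-2-yn-1-ol, via silylated propargylic alcohol 3 (not isolated)
Conditions: ZnMe2 (3 equiv), (S,S)-ProPhenol (10 mol %), Ph3PO (20 mol %), toluene, 0 °C to rt; then K2CO3 (cat.), MeOH, rt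
Reagents that add atoms: trimethylsilylacetylene C#C[Si](C)(C)C
Why: Catalytic asymmetric alkynylation, in which the zinc alkynylide adds to the Si face of the aldehyde inside the dinuclear zinc–ProPhenol pocket and sets the only externally controlled stereocentre (S), followed by methoxide-mediated protodesilylation of the alkyne.

**Step 2**
Reactants: 4 (S)-1-(furan-2-yl)prop-2-yn-1-ol
Product: 5 (2S)-2-ethynyl-6-hydroxy-2H-pyran-3(6H)-one (mixture at the hemiacetal carbon)
Conditions: NBS (1.1 equiv), NaHCO3, NaOAc, THF/H2O 4:1, 0 °C
Reagents that add atoms: water O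
Why: Achmatowicz rearrangement, in which oxidation of the furan, opening to the cis-enedione and closure of the carbinol oxygen onto the aldehyde give the pyranone without touching the carbinol stereocentre (C3).

**Step 3**
Reactants: 5 (2S)-2-ethynyl-6-hydroxy-2H-pyran-3(6H)-one
Product: 6 (6S)-6-ethynyl-2H-pyran-2,5(6H)-dione
Conditions: CrO3, H2SO4, acetone, 0 °C, short contact, used at once
Reagents that add atoms: none
Why: Jones oxidation of the lactol to the lactone (C7), which leaves the enone and the terminal alkyne intact.

**Step 4**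
Reactants: 6 (6S)-6-ethynyl-2H-pyran-2,5(6H)-dione
Product: 7 (5R,6S)-6-ethynyl-5-hydroxy-5,6-dihydro-2H-pyran-2-one (hydroxyl trans to ethynyl)
Conditions: NaBH4, CeCl3·7H2O, MeOH/CH2Cl2, −78 °C
Reagents that add atoms: none
Why: Luche 1,2-reduction, in which hydride is delivered axially to the cerium-activated ketone of the half-chair with the ethynyl group pseudo-equatorial, so the C4 hydroxyl is expected trans to the C3 ethynyl group (should the cis alcohol prevail, plain benzoylation would replace step 5).

**Step 5**
Reactants: 7 (5R,6S)-6-ethynyl-5-hydroxy-5,6-dihydro-2H-pyran-2-one; 8 benzoic acid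
Product: 9 (5S,6S)-6-ethynyl-2-oxo-5,6-dihydro-2H-pyran-5-yl benzoate (benzoate cis to ethynyl)
Conditions: PPh3, DIAD, THF, 0 °C to rt
Reagents that add atoms: benzoic acid OC(=O)c1ccccc1
Why: Mitsunobu reaction, in which SN2 displacement of the oxyphosphonium by benzoate inverts C4 and installs the first benzoate of the target cis to the C3 substituent.

**Step 6**
Reactants: 9 (5S,6S)-6-ethynyl-2-oxo-5,6-dihydro-2H-pyran-5-yl benzoate
Product: 10 4-O-benzoyl-6,7-dideoxy-L-gulo-hept-6-ynono-1,5-lactone
Conditions: OsO4 (2 mol %), N-methylmorpholine N-oxide (1.5 equiv), citric acid, tBuOH/H2O, 0 °C to rt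
Reagents that add atoms: N-methylmorpholine N-oxide C[N+]1([O-])CCOCC1; water O
Why: Upjohn dihydroxylation, in which OsO4 adds suprafacially to the lactone alkene from the face opposite to the C4 benzoate and the C3 ethynyl group (which are cis to each other), so the new C5 hydroxyl is trans to the benzoate, while the alkyne is far less reactive and the acidic medium suppresses benzoyl migration.

**Step 7**
Reactants: 10 4-O-benzoyl-6,7-dideoxy-L-gulo-hept-6-ynono-1,5-lactone
Product: 11 4-O-benzoyl-6,7-dideoxy-2,3-bis-O-(triethylsilyl)-L-gulo-hept-6-ynono-1,5-lactone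
Conditions: Et3SiOTf (2.5 equiv), 2,6-lutidine, CH2Cl2, −78 to 0 °C
Reagents that add atoms: triethylsilyl trifluoromethanesulfonate CC[Si](CC)(CC)OS(=O)(=O)C(F)(F)F
Why: Silylation of both hydroxyls with a silyl triflate and a hindered base gives ethers that tolerate the later enolisation and come off under mild acid.

**Step 8**
Reactants: 11 the bis-silylated alkynyl lactone; 8 benzoic acid
Product: 12 the L-gulo lactone 11 in which the ethynyl group has become a (Z)-2-(benzoyloxy)ethenyl group
Conditions: Ru(η3-CH2C(CH3)CH2)2(Ph2P(CH2)4PPh2) (2 mol %), benzoic acid (1.1 equiv), toluene, 60 °C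
Reagents that add atoms: benzoic acid OC(=O)c1ccccc1
Why: Ruthenium-catalysed anti-Markovnikov addition of a carboxylic acid to a terminal alkyne via a ruthenium vinylidene, which with this bis(allyl) diphosphine catalyst type gives the (Z)-enol ester and so installs the second benzoate with the geometry the key step needs.

**Step 9**
Reactants: 12 the (Z)-2-(benzoyloxy)ethenyl lactone
Product: 15 2,5-bis(benzoyloxy)-1,6-bis(triethylsilyloxy)cyclohex-3-ene-1-carboxylic acid (ring stereocentres as in 17), via cyclic silyl ketene acetal 13 (not isolated), via trimethylsilyl ester 14 (not isolated)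
Conditions: LiN(iPr)2 (1.3 equiv), Me3SiCl/NEt3 (premixed, present from the start), THF, −100 to −78 °C; warm to rt, then toluene, 80 °C; aqueous citric acid work-up
Reagents that add atoms: none
Why: Kinetic deprotonation of 12 at C6 with in situ silylation gives the cyclic silyl ketene acetal 13, whose C6=C7–O–C3–C2=C1 array undergoes a suprafacial [3,3]-sigmatropic shift in which the lactone C3–O bond breaks as C1–C6 forms, leaving trimethylsilyl ester 14 that is hydrolysed on work-up. The closest known reaction type is the Ireland–Claisen rearrangement of 6-alkenyl δ-lactone silyl ketene acetals to cyclohexenecarboxylic acids. The six-membered carbocycle C1–C6 is closed through a boat transition state resembling a bicyclo[2.2.2]octene, the only one open to an endocyclic ketene acetal, with the alkenyl arm pseudo-axial and the C4 benzoate and C5 silyloxy group both pseudo-equatorial, so the ring C2=C3 alkene is cis. C6 is controlled by the C3 stereocentre, since the arm can reach only the ketene acetal face on which it stands, which is the face anti to the C5 oxygen, so that the C6 silyloxy group ends trans to O5 and the carboxyl carbon C7 cis to it. C1 is controlled by the Z geometry of the enol benzoate, which in the boat turns the benzoyloxy group toward the C4–C5 bridge and hence cis to the C6 oxygen and cis to the C4 benzoate. The step needs enolisation of the lactone without β-elimination of the C5 silyloxy group and without attack on the two benzoates, which the hindered amide base, trapping by Me3SiCl already present at −100 °C and the absence of any other acidic C–H should secure.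

**Step 10**
Reactants: 15 the cyclohexenecarboxylic acid
Product: 16 [2,5-bis(benzoyloxy)-1,6-bis(triethylsilyloxy)cyclohex-3-en-1-yl]methanol (ring stereocentres as in 17)
Conditions: BH3·SMe2 (2 equiv), THF, 0 °C to rt; MeOH quench
Reagents that add atoms: none
Why: Chemoselective borane reduction of a free carboxylic acid via its acyloxyborane, which is faster than reaction with benzoate esters, silyl ethers or the hindered, inductively deactivated ring alkene.

**Step 11**
Reactants: 16 the bis-silylated primary alcohol
Product: 17 (1S,4R,5S,6R)-5,6-dihydroxy-6-(hydroxymethyl)cyclohex-2-ene-1,4-diyl dibenzoate (target)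
Conditions: HF·pyridine, pyridine/THF, 0 °C to rt
Reagents that add atoms: none
Why: Fluoride-mediated desilylation under buffered acidic conditions removes both triethylsilyl ethers and avoids the benzoyl migration that a basic fluoride source could cause.

**Compound list**
1 | furfural (furan-2-carbaldehyde) | O=Cc1ccco1 | starting material
2 | trimethylsilylacetylene | C#C[Si](C)(C)C | starting material
3 | (S)-1-(furan-2-yl)-3-(trimethylsilyl)prop-2-yn-1-ol | O[C@@H](C#C[Si](C)(C)C)c1ccco1 | intermediate (not isolated)
4 | (S)-1-(furan-2-yl)prop-2-yn-1-ol | O[C@@H](C#C)c1ccco1 | intermediate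
5 | (2S)-2-ethynyl-6-hydroxy-2H-pyran-3(6H)-one, both hemiacetal epimers | OC1O[C@@H](C#C)C(=O)C=C1 | intermediate
6 | (6S)-6-ethynyl-2H-pyran-2,5(6H)-dione | O=C1O[C@@H](C#C)C(=O)C=C1 | intermediate
7 | (5R,6S)-6-ethynyl-5-hydroxy-5,6-dihydro-2H-pyran-2-one (OH trans to ethynyl) | O=C1O[C@@H](C#C)[C@H](O)C=C1 | intermediate
8 | benzoic acid | OC(=O)c1ccccc1 | starting material
9 | (5S,6S)-6-ethynyl-2-oxo-5,6-dihydro-2H-pyran-5-yl benzoate (benzoate cis to ethynyl) | O=C1O[C@@H](C#C)[C@@H](OC(=O)c2ccccc2)C=C1 | intermediate
10 | 4-O-benzoyl-6,7-dideoxy-L-gulo-hept-6-ynono-1,5-lactone | O=C1O[C@@H](C#C)[C@@H](OC(=O)c2ccccc2)[C@H](O)[C@@H]1O | intermediate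
11 | 4-O-benzoyl-6,7-dideoxy-2,3-bis-O-(triethylsilyl)-L-gulo-hept-6-ynono-1,5-lactone | O=C1O[C@@H](C#C)[C@@H](OC(=O)c2ccccc2)[C@H](O[Si](CC)(CC)CC)[C@@H]1O[Si](CC)(CC)CC | intermediate
12 | lactone 11 with the ethynyl group replaced by a (Z)-2-(benzoyloxy)ethenyl group (benzoate at C4 cis to the arm, silyloxy at C5 trans to the benzoate, silyloxy at C6 cis to that at C5) | O=C1O[C@@H](/C=C\OC(=O)c2ccccc2)[C@@H](OC(=O)c2ccccc2)[C@H](O[Si](CC)(CC)CC)[C@@H]1O[Si](CC)(CC)CC | intermediate
13 | cyclic trimethylsilyl ketene acetal of 12 (2-trimethylsilyloxy-3,4-dihydro-2H-pyran with C6=C7 in the ring) | C[Si](C)(C)OC1=C(O[Si](CC)(CC)CC)[C@@H](O[Si](CC)(CC)CC)[C@H](OC(=O)c2ccccc2)[C@H](/C=C\OC(=O)c2ccccc2)O1 | intermediate (not isolated)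
14 | trimethylsilyl ester of acid 15 | O=C(O[C@H]1C=C[C@@H](OC(=O)c2ccccc2)[C@H](O[Si](CC)(CC)CC)[C@]1(O[Si](CC)(CC)CC)C(=O)O[Si](C)(C)C)c1ccccc1 | intermediate (not isolated)
15 | 2,5-bis(benzoyloxy)-1,6-bis(triethylsilyloxy)cyclohex-3-ene-1-carboxylic acid (O1 and O4 cis, O5 trans to O4, O6 cis to O1, carboxyl cis to O5) | O=C(O[C@H]1C=C[C@@H](OC(=O)c2ccccc2)[C@H](O[Si](CC)(CC)CC)[C@]1(O[Si](CC)(CC)CC)C(O)=O)c1ccccc1 | intermediate
16 | [2,5-bis(benzoyloxy)-1,6-bis(triethylsilyloxy)cyclohex-3-en-1-yl]methanol (same arrangement as 15) | O=C(O[C@H]1C=C[C@@H](OC(=O)c2ccccc2)[C@H](O[Si](CC)(CC)CC)[C@]1(O[Si](CC)(CC)CC)CO)c1ccccc1 | intermediate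
17 | (1S,4R,5S,6R)-5,6-dihydroxy-6-(hydroxymethyl)cyclohex-2-ene-1,4-diyl dibenzoate | O=C(O[C@H]1C=C[C@@H](OC(=O)c2ccccc2)[C@H](O)[C@]1(O)CO)c1ccccc1 | target

**Total step count:** 11. **Longest linear sequence:** 11 steps (from furfural).

**Steps most likely to fail**

Step 9 (key step). The lithium enolate of 12 may expel the C5 silyloxy group before it is silylated, the amide base may cleave the enol benzoate, or the ketene acetal may decompose before it rearranges. The fallback sets out from 12 and comes back at 16; it closes the same C1–C6 bond without any enolate, by a thermal Claisen rearrangement at the aldehyde oxidation level. Lactone 12 would be reduced with disiamylborane (THF, rt), a reagent that stops at the lactol and spares benzoates, to the lactol F1. PPh3/CCl4 would turn it into the glycosyl chloride F2, and DBU (toluene, 60 °C) would eliminate HCl to the 2-silyloxy glycal F3, a 2-alkenyl-3,4-dihydro-2H-pyran with the same six atoms in place as in 13. Heating F3 in o-dichlorobenzene at about 180 °C should give, through the same boat transition state and hence with the same C1 and C6 configurations, the cyclohexene carbaldehyde F4, which NaBH4 (MeOH/THF, 0 °C) would reduce to 16.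

Step 3. Acid-promoted enolisation of dione 6 toward the aromatic, achiral 5-hydroxy-2-pyranone would erase the only stereocentre. The fallback sets out from 5 and comes back at 9; the ketone is reduced while C7 is still an acetal, so the dione is never formed. Lactol 5 would be converted with HC(OMe)3 and BF3·OEt2 (Et2O, 0 °C) into the methyl glycoside F5. Luche reduction would give the trans allylic alcohol F6, and Mitsunobu inversion with 8 the cis benzoate F7. Oxidation of the allylic acetal carbon with m-CPBA/BF3·OEt2 followed by NEt3 (fragmentation of the peroxy acetal) should then give lactone 9.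

Step 8. Benzoate may add with the wrong regiochemistry (geminal enol ester) or with partial loss of Z selectivity, because the propargylic acyloxy group and the neighbouring benzoate can bind ruthenium or perturb the vinylidene. The fallback sets out from 11 and comes back at 12; the Z geometry is fixed first in a C–B bond and the C–O bond is made afterwards. Rhodium-catalysed trans-hydroboration of 11 with pinacolborane ([RhCl(cod)]2, P(iPr)3, NEt3, cyclohexane) would give the (Z)-alkenylboronate F8. A Chan–Lam-type copper-mediated oxidative coupling with 8 (Cu(OAc)2, DMAP, 4 Å sieves, O2, CH2Cl2) should replace boron by benzoate with retention of alkene geometry and give 12.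

**Further compounds**
F1 | step 9 | lactol from 12 (C7 hemiacetal, both epimers) | OC1O[C@@H](/C=C\OC(=O)c2ccccc2)[C@@H](OC(=O)c2ccccc2)[C@H](O[Si](CC)(CC)CC)[C@@H]1O[Si](CC)(CC)CC
F2 | step 9 | glycosyl chloride from F1 | ClC1O[C@@H](/C=C\OC(=O)c2ccccc2)[C@@H](OC(=O)c2ccccc2)[C@H](O[Si](CC)(CC)CC)[C@@H]1O[Si](CC)(CC)CC
F3 | step 9 | 2-silyloxy glycal (C7=C6 enol ether in the ring, Z-benzoyloxyvinyl arm at C3) | C1=C(O[Si](CC)(CC)CC)[C@@H](O[Si](CC)(CC)CC)[C@H](OC(=O)c2ccccc2)[C@H](/C=C\OC(=O)c2ccccc2)O1
F4 | step 9 | 2,5-bis(benzoyloxy)-1,6-bis(triethylsilyloxy)cyclohex-3-ene-1-carbaldehyde (stereocentres as in 15) | O=C(O[C@H]1C=C[C@@H](OC(=O)c2ccccc2)[C@H](O[Si](CC)(CC)CC)[C@]1(O[Si](CC)(CC)CC)C=O)c1ccccc1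
F5 | step 3 | (2S)-2-ethynyl-6-methoxy-2H-pyran-3(6H)-one | COC1O[C@@H](C#C)C(=O)C=C1
F6 | step 3 | trans allylic alcohol from F5 | COC1O[C@@H](C#C)[C@H](O)C=C1
F7 | step 3 | cis benzoate from F6 | COC1O[C@@H](C#C)[C@@H](OC(=O)c2ccccc2)C=C1
F8 | step 8 | lactone 11 with the ethynyl group replaced by a (Z)-2-(pinacolboryl)ethenyl group | O=C1O[C@@H](/C=C\B2OC(C)(C)C(C)(C)O2)[C@@H](OC(=O)c2ccccc2)[C@H](O[Si](CC)(CC)CC)[C@@H]1O[Si](CC)(CC)CC
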